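**Retrosynthetic overview**
1. Astepyrazinol B ⇐ catalytic asymmetric hydrogenation of the exocyclic C=C of a (Z)-3-(pyrazinonylmethylidene)-7-prenyloxindole; the base-labile C3–H centre is created in the last step.
2. That alkylidene oxindole ⇐ intermolecular aldol condensation (Knoevenagel type) of C3 of 7-prenyloxindole with 3-methoxy-5-methyl-6-oxo-1,6-dihydropyrazine-2-carbaldehyde (key C–C bond).
3. Pyrazinone aldehyde ⇐ C2-symmetric 2,5-dichloro-3,6-dimethylpyrazine: one CH3 → CHO; the CHO then differentiates the two chlorides (methoxide SNAr ortho to CHO; the other Cl → OPMB → C=O).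
4. 7-Prenyloxindole ⇐ 7-bromooxindole + tributyl(prenyl)stannane (Stille).
5. Ring order: no ring is built; the pyrazine and oxindole rings are bought preformed and only functionalised, then joined in the penultimate step.

Assumption: the facial sense of the final hydrogenation cannot be predicted with certainty, so the ligand antipode that gives the (S)-product is chosen on test scale (chiral HPLC, optical rotation against the natural product); the product is handled under neutral conditions only.

**Step 1**
Reactants: 1 3-chloro-2,5-dimethylpyrazine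
Product: 2 3-chloro-2,5-dimethylpyrazine 1-oxide
Conditions: mCPBA (1.3 equiv), CHCl3, 50 °C
Reagents that add atoms: mCPBA, OOC(=O)c1cccc(Cl)c1
Why: Peracid N-oxidation goes to N1, the ring nitrogen not flanked by the electron-withdrawing C–Cl and therefore the less hindered and more nucleophilic one.

**Step 2**
Reactants: 2 3-chloro-2,5-dimethylpyrazine 1-oxide
Product: 3 2,5-dichloro-3,6-dimethylpyrazine
Conditions: POCl3 (neat), 100 °C
Reagents that add atoms: phosphoryl chloride, O=P(Cl)(Cl)Cl
Why: Deoxygenative chlorination of an azine N-oxide: O-phosphorylation activates the ring, chloride adds at the only free α-carbon (C6) and loss of dichlorophosphate rearomatises to the C2-symmetric dichloride.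

**Step 3**
Reactants: 3 2,5-dichloro-3,6-dimethylpyrazine
Product: 4 2-(bromomethyl)-3,6-dichloro-5-methylpyrazine
Conditions: NBS (0.9 equiv), AIBN (5 mol %), PhCF3, 85 °C
Reagents that add atoms: N-bromosuccinimide, O=C1CCC(=O)N1Br
Why: Wohl–Ziegler radical bromination of an azine-benzylic methyl; because 3 is C2-symmetric only one monobromide can form, and sub-stoichiometric NBS keeps over-bromination low (unreacted 3 is recycled).

**Step 4**
Reactants: 4 2-(bromomethyl)-3,6-dichloro-5-methylpyrazine
Product: 6 3,6-dichloro-5-methylpyrazine-2-carbaldehyde, via alkoxyammonium bromide 5 (not isolated)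
Conditions: NMO (4 equiv), 4 Å MS, MeCN, rt
Reagents that add atoms: N-methylmorpholine N-oxide, C[N+]1([O-])CCOCC1
Why: Kornblum-type N-oxide oxidation: SN2 displacement of bromide by the N-oxide oxygen, then base-induced elimination of N-methylmorpholine from the alkoxyammonium salt, under conditions too mild for SNAr at the C–Cl bonds.

**Step 5**
Reactants: 6 3,6-dichloro-5-methylpyrazine-2-carbaldehyde
Product: 7 6-chloro-3-methoxy-5-methylpyrazine-2-carbaldehyde
Conditions: NaOMe (1.0 equiv), THF/MeOH, −40 to 0 °C
Reagents that add atoms: sodium methoxide, C[O-].[Na+]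
Why: Regioselective SNAr: the C3–Cl is ortho to the formyl group and α to N4, so its Meisenheimer anion is delocalised into the C=O, whereas the C6–Cl is meta to CHO and next to the donor methyl; one equivalent at low temperature stops at mono-substitution.

**Step 6**
Reactants: 7 6-chloro-3-methoxy-5-methylpyrazine-2-carbaldehyde
Product: 8 6-chloro-2-(dimethoxymethyl)-3-methoxy-5-methylpyrazine
Conditions: HC(OMe)3 (3 equiv), TsOH·H2O (5 mol %), MeOH, 50 °C
Reagents that add atoms: trimethyl orthoformate, COC(OC)OC
Why: Acid-catalysed acetalisation driven by the orthoformate masks the aldehyde against alkoxide addition and Cannizzaro/Tishchenko chemistry in the next step.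

**Step 7**
Reactants: 8 6-chloro-2-(dimethoxymethyl)-3-methoxy-5-methylpyrazine
Product: 9 2-(dimethoxymethyl)-3-methoxy-6-[(4-methoxybenzyl)oxy]-5-methylpyrazine
Conditions: 4-MeOC6H4CH2OH (1.3 equiv), NaH (1.3 equiv), DMF, 0 °C then 90 °C
Reagents that add atoms: 4-methoxybenzyl alcohol, COc1ccc(CO)cc1
Why: SNAr (addition–elimination) at the remaining α-chloroazine carbon by a primary alkoxide in a dipolar aprotic solvent; the para-methoxy group deactivates the ring, hence the heating, and the acetal and methyl lactim ether are inert to base.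

**Step 8**
Reactants: 9 2-(dimethoxymethyl)-3-methoxy-6-[(4-methoxybenzyl)oxy]-5-methylpyrazine
Product: 11 3-methoxy-5-methyl-6-oxo-1,6-dihydropyrazine-2-carbaldehyde, via pyrazinone dimethyl acetal 10 (not isolated)
Conditions: TFA/CH2Cl2/H2O (5:4:1), 0 °C to rt
Reagents that add atoms: water, O
Why: Acidolysis: N-protonation releases the PMB cation (SN1, trapped by water) to unmask the pyrazinone, and the same aqueous acid hydrolyses the dimethyl acetal, while the methyl lactim ether survives TFA at room temperature.

**Step 9**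
Reactants: 12 7-bromoindolin-2-one (7-bromooxindole); 13 tributyl(3-methylbut-2-en-1-yl)stannane
Product: 14 7-(3-methylbut-2-en-1-yl)indolin-2-one (7-prenyloxindole)
Conditions: Pd(PPh3)4 (5 mol %), DMF, 100 °C
Reagents that add atoms: none
Why: Stille cross-coupling transfers the prenyl group through its unsubstituted α-carbon to give the linear prenyl arene, and the neutral conditions tolerate the free lactam N–H and the acidic C3–H2.

**Step 10**
Reactants: 14 7-(3-methylbut-2-en-1-yl)indolin-2-one; 11 3-methoxy-5-methyl-6-oxo-1,6-dihydropyrazine-2-carbaldehyde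
Product: 16 (Z)-3-[(3-methoxy-5-methyl-6-oxo-1,6-dihydropyrazin-2-yl)methylidene]-7-(3-methylbut-2-en-1-yl)indolin-2-one, via aldol adduct 15 (not isolated)
Conditions: piperidine (0.2 equiv), AcOH (0.2 equiv), EtOH, 78 °C
Reagents that add atoms: none
Why: Intermolecular aldol addition of the oxindole C3 enolate to the aldehyde followed by E1cB dehydration (Knoevenagel-type aldol condensation) forms the key C–C bond; the pyrazinone N–H···O=C2 hydrogen bond makes the (Z)-isomer the thermodynamic product, which precipitates.

**Step 11**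
Reactants: 16 (Z)-3-[(3-methoxy-5-methyl-6-oxo-1,6-dihydropyrazin-2-yl)methylidene]-7-(3-methylbut-2-en-1-yl)indolin-2-one
Product: 17 (S)-3-[(3-methoxy-5-methyl-6-oxo-1,6-dihydropyrazin-2-yl)methyl]-7-(3-methylbut-2-en-1-yl)indolin-2-one (astepyrazinol B)
Conditions: [Rh(cod)2]BF4 (2 mol %), ZhaoPhos (bisphosphine–thiourea, antipode giving S, 2.2 mol %), H2 (50 bar), CH2Cl2/i-PrOH, 30 °C
Reagents that add atoms: none
Why: Rh(I)–bisphosphine asymmetric hydrogenation: the lactam carbonyl binds the catalyst so that H2 adds to one face of the single (Z)-alkene and sets C3 as (S) under neutral conditions, while the unchelated trisubstituted prenyl alkene is not reduced.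

**Compound list**
1 | 3-chloro-2,5-dimethylpyrazine | Cc1cnc(C)c(Cl)n1 | starting material
2 | 3-chloro-2,5-dimethylpyrazine 1-oxide | Cc1c[n+]([O-])c(C)c(Cl)n1 | intermediate
3 | 2,5-dichloro-3,6-dimethylpyrazine | Cc1nc(Cl)c(C)nc1Cl | intermediate
4 | 2-(bromomethyl)-3,6-dichloro-5-methylpyrazine | BrCc1nc(Cl)c(C)nc1Cl | intermediate
5 | 4-[(3,6-dichloro-5-methylpyrazin-2-yl)methoxy]-4-methylmorpholin-4-ium bromide | C[N+]1(OCc2nc(Cl)c(C)nc2Cl)CCOCC1.[Br-] | intermediate (not isolated)
6 | 3,6-dichloro-5-methylpyrazine-2-carbaldehyde | O=Cc1nc(Cl)c(C)nc1Cl | intermediate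
7 | 6-chloro-3-methoxy-5-methylpyrazine-2-carbaldehyde | O=Cc1nc(Cl)c(C)nc1OC | intermediate
8 | 6-chloro-2-(dimethoxymethyl)-3-methoxy-5-methylpyrazine | COC(OC)c1nc(Cl)c(C)nc1OC | intermediate
9 | 2-(dimethoxymethyl)-3-methoxy-6-[(4-methoxybenzyl)oxy]-5-methylpyrazine | COC(OC)c1nc(OCc2ccc(OC)cc2)c(C)nc1OC | intermediate
10 | 6-(dimethoxymethyl)-5-methoxy-3-methylpyrazin-2(1H)-one | COC(OC)c1[nH]c(=O)c(C)nc1OC | intermediate (not isolated)
11 | 3-methoxy-5-methyl-6-oxo-1,6-dihydropyrazine-2-carbaldehyde | COc1nc(C)c(=O)[nH]c1C=O | intermediate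
12 | 7-bromoindolin-2-one | O=C1Cc2cccc(Br)c2N1 | starting material
13 | tributyl(3-methylbut-2-en-1-yl)stannane | CCCC[Sn](CCCC)(CCCC)CC=C(C)C | starting material
14 | 7-(3-methylbut-2-en-1-yl)indolin-2-one | O=C1Cc2cccc(CC=C(C)C)c2N1 | intermediate
15 | 3-[hydroxy(3-methoxy-5-methyl-6-oxo-1,6-dihydropyrazin-2-yl)methyl]-7-(3-methylbut-2-en-1-yl)indolin-2-one (racemic diastereomer mixture) | COc1nc(C)c(=O)[nH]c1C(O)C1C(=O)Nc2c(CC=C(C)C)cccc21 | intermediate (not isolated)
16 | (Z)-3-[(3-methoxy-5-methyl-6-oxo-1,6-dihydropyrazin-2-yl)methylidene]-7-(3-methylbut-2-en-1-yl)indolin-2-one | COc1nc(C)c(=O)[nH]c1/C=C1\C(=O)Nc2c(CC=C(C)C)cccc21 | intermediate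
17 | (S)-3-[(3-methoxy-5-methyl-6-oxo-1,6-dihydropyrazin-2-yl)methyl]-7-(3-methylbut-2-en-1-yl)indolin-2-one, astepyrazinol B | COc1nc(C)c(=O)[nH]c1C[C@@H]1C(=O)Nc2c(CC=C(C)C)cccc21 | target

**Totals**
Total step count: 11. Longest linear sequence: 10 (steps 1–8, 10, 11).

**Three steps most likely to fail**

Step 11 (enantioselectivity, facial sense and possible catalyst inhibition by the pyrazinone are not assured). The fallback sets out from 16 and comes back at 17. The exocyclic alkene of 16 is reduced without a chiral catalyst by conjugate hydride addition (NaBH4, THF/MeOH, 0 °C; the prenyl alkene is inert) to racemic 3-[(3-methoxy-5-methyl-6-oxo-1,6-dihydropyrazin-2-yl)methyl]-7-(3-methylbut-2-en-1-yl)indolin-2-one F3. The enantiomers are separated by preparative chiral SFC (amylose-type phase, CO2/MeOH, no basic additive) to give 17. The unwanted (R)-3-[(3-methoxy-5-methyl-6-oxo-1,6-dihydropyrazin-2-yl)methyl]-7-(3-methylbut-2-en-1-yl)indolin-2-one F4 is racemised with catalytic Et3N in MeOH back to F3 and recycled.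

Step 7 (the chloride is deactivated by the para-methoxy group and may resist thermal SNAr or give ether exchange). The fallback sets out from 8 and comes back at 10. Pd-catalysed hydroxylation of the C–Cl bond (tBuBrettPhos Pd G3 2 mol %, KOH 3 equiv, 1,4-dioxane/H2O, 80 °C, then neutralisation) gives the pyrazinone acetal 10 directly, here isolated. Compound 10 is then hydrolysed to 11 with the aqueous TFA of step 8, so the PMB ether 9 is bypassed. This fallback makes no new compound (F0).

Step 3 (radical bromination of methylpyrazines is often low-yielding and gives statistical over-bromination). The fallback sets out from 3 and comes back at 6. One methyl group is deprotonated with LDA (1.05 equiv, THF, −78 °C) to give [(3,6-dichloro-5-methylpyrazin-2-yl)methyl]lithium F1, not isolated; a second deprotonation of the mono-anion is unfavourable, so mono-selectivity is charge-controlled. The anion is hydroxylated at −78 °C with 2-(phenylsulfonyl)-3-phenyloxaziridine and quenched with NH4Cl to give (3,6-dichloro-5-methylpyrazin-2-yl)methanol F2. Dess–Martin periodinane (CH2Cl2, rt) then oxidises F2 to aldehyde 6, bypassing 4 and 5.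

**Further compounds**
F1 | step 3 | [(3,6-dichloro-5-methylpyrazin-2-yl)methyl]lithium | [Li]Cc1nc(Cl)c(C)nc1Cl
F2 | step 3 | (3,6-dichloro-5-methylpyrazin-2-yl)methanol | OCc1nc(Cl)c(C)nc1Cl
F0 | step 7 | none | none
F3 | step 11 | racemic 3-[(3-methoxy-5-methyl-6-oxo-1,6-dihydropyrazin-2-yl)methyl]-7-(3-methylbut-2-en-1-yl)indolin-2-one | COc1nc(C)c(=O)[nH]c1CC1C(=O)Nc2c(CC=C(C)C)cccc21
F4 | step 11 | (R)-3-[(3-methoxy-5-methyl-6-oxo-1,6-dihydropyrazin-2-yl)methyl]-7-(3-methylbut-2-en-1-yl)indolin-2-one | COc1nc(C)c(=O)[nH]c1C[C@H]1C(=O)Nc2c(CC=C(C)C)cccc21
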